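**Retrosynthetic overview**
- Labdane numbering is used: Br at C-3, ring-fusion carbons C-5 and C-10, carbinol C-8 with its methyl C-17, side chain on C-9, carbinol C-13. In the target the C-9 chain is trans and the 8-OH cis to the C-10 methyl.
- C-8 carbinol ⇐ methyl addition to a 17-nor-8-ketone (attack anti to the axial C-10 methyl) ⇐ exocyclic 8(17)-alkene.
- Rings A then B, in one operation ⇐ catalyst-controlled bromonium-induced chair–chair bicyclization of a (6Z,10E)-geranyllinalool silyl ether (E alkene → trans fusion, Z alkene → axial C-9 chain).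
- Triene ⇐ Z-selective Julia–Kocienski olefination of (E)-geranylacetone with a tetrazolyl sulfone cut from (R)-linalool, which supplies C-13 (R).

Assumptions: (R)-(−)-linalool (≥97% ee) and (E)-geranylacetone (≥96% E) are purchased. The enantiomer of the catalyst of step 6 is chosen to give the 3R bromide; the sense is checked in the first run.

**Step 1**
Reactants: 1 (R)-(−)-linalool
Product: 2 tert-butyl{[(3R)-3,7-dimethylocta-1,6-dien-3-yl]oxy}dimethylsilane
Conditions: TBSOTf, 2,6-lutidine, CH2Cl2, 0 °C → rt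
Reagents that add atoms: tert-butyldimethylsilyl trifluoromethanesulfonate, CC(C)(C)[Si](C)(C)OS(=O)(=O)C(F)(F)F
Why: O-silylation of the tertiary allylic alcohol breaks no bond at the stereocenter (3R kept) and masks the only oxygen that could later capture the C-8 cation.

**Step 2**
Reactants: 2 tert-butyl{[(3R)-3,7-dimethylocta-1,6-dien-3-yl]oxy}dimethylsilane
Product: 4 (4R)-4-[(tert-butyldimethylsilyl)oxy]-4-methylhex-5-en-1-ol, via aldehyde 3 (not isolated)
Conditions: O3, CH2Cl2/MeOH, pyridine (cat.), Sudan Red 7B, −78 °C; then NaBH4, −78 → 0 °C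
Reagents that add atoms: ozone, [O-][O+]=O
Why: Chemoselective ozonolysis with reductive work-up, because the electron-rich trisubstituted alkene reacts far faster than the vinyl group deactivated by the allylic silyloxy group; the carbinol center is untouched.

**Step 3**
Reactants: 4 (4R)-4-[(tert-butyldimethylsilyl)oxy]-4-methylhex-5-en-1-ol
Product: 5 5-({(4R)-4-[(tert-butyldimethylsilyl)oxy]-4-methylhex-5-en-1-yl}sulfanyl)-1-methyl-1H-tetrazole
Conditions: 1-methyl-1H-tetrazole-5-thiol, PPh3, DIAD, THF, 0 °C → rt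
Reagents that add atoms: 1-methyl-1H-tetrazole-5-thiol, Cn1nnnc1S
Why: Mitsunobu thioetherification of the primary alcohol by the acidic thiol (SN2 at CH2, no stereocenter involved).

**Step 4**
Reactants: 5 5-({(4R)-4-[(tert-butyldimethylsilyl)oxy]-4-methylhex-5-en-1-yl}sulfanyl)-1-methyl-1H-tetrazole
Product: 6 5-({(4R)-4-[(tert-butyldimethylsilyl)oxy]-4-methylhex-5-en-1-yl}sulfonyl)-1-methyl-1H-tetrazole
Conditions: (NH4)6Mo7O24·4H2O (10 mol %), 30% H2O2, EtOH, 0 °C → rt
Reagents that add atoms: hydrogen peroxide, OO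
Why: Molybdate-catalysed sulfide-to-sulfone oxidation leaves the isolated vinyl group and the silyl ether alone.

**Step 5**
Reactants: 6 5-({(4R)-4-[(tert-butyldimethylsilyl)oxy]-4-methylhex-5-en-1-yl}sulfonyl)-1-methyl-1H-tetrazole; 7 (E)-geranylacetone
Product: 8 tert-butyldimethyl{[(3R,6Z,10E)-3,7,11,15-tetramethylhexadeca-1,6,10,14-tetraen-3-yl]oxy}silane
Conditions: LiN(SiMe3)2, THF, −78 °C → rt; AgNO3-silica chromatography
Reagents that add atoms: none
Why: Julia–Kocienski olefination in its Z-selective ketone variant (1-methyltetrazolyl sulfone, lithium amide, low temperature) places the sulfone-derived chain cis to the larger ketone substituent, giving the 6Z alkene, while the 10E alkene comes unchanged from 7.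

**Step 6**
Reactants: 8 tert-butyldimethyl{[(3R,6Z,10E)-3,7,11,15-tetramethylhexadeca-1,6,10,14-tetraen-3-yl]oxy}silane
Product: 9 tert-butyl({(3R)-5-[(1S,4aS,6R,8aS)-6-bromo-5,5,8a-trimethyl-2-methylidenedecahydronaphthalen-1-yl]-3-methylpent-1-en-3-yl}oxy)dimethylsilane
Conditions: 1,3-dibromo-5,5-dimethylhydantoin (1.1 equiv), N-triflyl thiophosphoramide of 3,3′-bis(2,4,6-triisopropylphenyl)-1,1′-bi-2-naphthol (10 mol %, using the enantiomer that gives 9), toluene, −78 °C
Reagents that add atoms: 1,3-dibromo-5,5-dimethylhydantoin, CC1(C)N(Br)C(=O)N(Br)C1=O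
Why: Proposed new method: the chiral thiophosphoramide (P=S activates Br+, N–H binds the hydantoin) delivers bromine to one face of the terminal alkene, as in the known catalytic asymmetric bromocyclization of homogeranylarenes and the achiral bromonium polyene cyclization with Et2SBr·SbBrCl5; the bromonium then opens through a chair–chair transition state in which the 10E alkene gives the trans ring fusion with equatorial bromine (C-3, C-5, C-10), the 6Z alkene puts the C-9 chain axial and anti to the C-10 methyl, and the C-8 cation (its only aligned ring hydrogen, axial 7-H, lies under that chain and 9-H is equatorial) loses a methyl proton to give the 8(17)-alkene.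

**Step 7**
Reactants: 9 tert-butyl({(3R)-5-[(1S,4aS,6R,8aS)-6-bromo-5,5,8a-trimethyl-2-methylidenedecahydronaphthalen-1-yl]-3-methylpent-1-en-3-yl}oxy)dimethylsilane
Product: 11 (1R,4aS,6R,8aR)-6-bromo-1-{(3R)-3-[(tert-butyldimethylsilyl)oxy]-3-methylpent-4-en-1-yl}-5,5,8a-trimethyloctahydronaphthalen-2(1H)-one, via spiro-epoxide 10 (not isolated)
Conditions: mCPBA, NaHCO3, CH2Cl2, 0 °C; then H5IO6, THF/H2O, 0 °C → rt
Reagents that add atoms: 3-chloroperbenzoic acid, OOC(=O)c1cccc(Cl)c1 (oxygen of 10); water, O (carbonyl oxygen of 11 after acid opening at C-8)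
Why: Prilezhaev epoxidation prefers the 1,1-disubstituted alkene over the deactivated vinyl group and periodic acid cleaves either epoxide epimer to the 17-nor ketone; C-17 is excised because oxygen reagents enter at C-8 anti to the C-10 methyl and would give the wrong carbinol epimer, and C-9 (equatorial H, poorly aligned for enolization) is kept.

**Step 8**
Reactants: 11 (1R,4aS,6R,8aR)-6-bromo-1-{(3R)-3-[(tert-butyldimethylsilyl)oxy]-3-methylpent-4-en-1-yl}-5,5,8a-trimethyloctahydronaphthalen-2(1H)-one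
Product: 12 (1R,2R,4aS,6R,8aR)-6-bromo-1-{(3R)-3-[(tert-butyldimethylsilyl)oxy]-3-methylpent-4-en-1-yl}-2,5,5,8a-tetramethyldecahydronaphthalen-2-ol
Conditions: MeLi, CeCl3, THF, −78 → 0 °C; aq. NH4Cl
Reagents that add atoms: methyllithium, [Li]C
Why: 1,2-Addition of the non-basic organocerium reagent (Imamoto conditions) by equatorial attack on the face away from the syn-axial C-10 methyl (as with 3,3,5-trimethylcyclohexanone) puts the methyl equatorial and the hydroxyl axial, cis to the C-10 methyl (8R), without epimerizing C-9.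

**Step 9**
Reactants: 12 (1R,2R,4aS,6R,8aR)-6-bromo-1-{(3R)-3-[(tert-butyldimethylsilyl)oxy]-3-methylpent-4-en-1-yl}-2,5,5,8a-tetramethyldecahydronaphthalen-2-ol
Product: 13 (1R,2R,4aS,6R,8aR)-6-bromo-1-[(3R)-3-hydroxy-3-methylpent-4-en-1-yl]-2,5,5,8a-tetramethyldecahydronaphthalen-2-ol
Conditions: Bu4NF, THF, 50 °C
Reagents that add atoms: none
Why: Fluoride-induced desilylation of the hindered tertiary silyl ether; the equatorial neopentyl-type bromide has no antiperiplanar hydrogen and is inert to fluoride.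

**Compound list**
1 | (R)-(−)-linalool, (3R)-3,7-dimethylocta-1,6-dien-3-ol | C=C[C@](C)(O)CCC=C(C)C | starting material
2 | tert-butyl{[(3R)-3,7-dimethylocta-1,6-dien-3-yl]oxy}dimethylsilane | C=C[C@](C)(O[Si](C)(C)C(C)(C)C)CCC=C(C)C | intermediate
3 | (4R)-4-[(tert-butyldimethylsilyl)oxy]-4-methylhex-5-enal | C=C[C@](C)(O[Si](C)(C)C(C)(C)C)CCC=O | intermediate (not isolated)
4 | (4R)-4-[(tert-butyldimethylsilyl)oxy]-4-methylhex-5-en-1-ol | C=C[C@](C)(O[Si](C)(C)C(C)(C)C)CCCO | intermediate
5 | 5-({(4R)-4-[(tert-butyldimethylsilyl)oxy]-4-methylhex-5-en-1-yl}sulfanyl)-1-methyl-1H-tetrazole | C=C[C@](C)(O[Si](C)(C)C(C)(C)C)CCCSc1nnnn1C | intermediate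
6 | 5-({(4R)-4-[(tert-butyldimethylsilyl)oxy]-4-methylhex-5-en-1-yl}sulfonyl)-1-methyl-1H-tetrazole | C=C[C@](C)(O[Si](C)(C)C(C)(C)C)CCCS(=O)(=O)c1nnnn1C | intermediate
7 | (E)-geranylacetone, (5E)-6,10-dimethylundeca-5,9-dien-2-one | CC(=O)CC/C=C(\C)CCC=C(C)C | starting material
8 | tert-butyldimethyl{[(3R,6Z,10E)-3,7,11,15-tetramethylhexadeca-1,6,10,14-tetraen-3-yl]oxy}silane | C=C[C@](C)(O[Si](C)(C)C(C)(C)C)CC/C=C(/C)CC/C=C(\C)CCC=C(C)C | intermediate
9 | tert-butyl({(3R)-5-[(1S,4aS,6R,8aS)-6-bromo-5,5,8a-trimethyl-2-methylidenedecahydronaphthalen-1-yl]-3-methylpent-1-en-3-yl}oxy)dimethylsilane (trans-decalin; Br equatorial and cis to the angular methyl; side chain axial and trans to it) | C=C[C@](C)(O[Si](C)(C)C(C)(C)C)CC[C@@H]1[C@]2(C)CC[C@@H](Br)C(C)(C)[C@H]2CCC1=C | intermediate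
10 | 8,17-epoxide of 9 (spiro-oxirane at the former methylidene carbon, oxygen mainly on the face of the side chain; both epimers converge) | C=C[C@](C)(O[Si](C)(C)C(C)(C)C)CC[C@@H]1[C@]2(C)CC[C@@H](Br)C(C)(C)[C@H]2CC[C@@]13CO3 | intermediate (not isolated)
11 | (1R,4aS,6R,8aR)-6-bromo-1-{(3R)-3-[(tert-butyldimethylsilyl)oxy]-3-methylpent-4-en-1-yl}-5,5,8a-trimethyloctahydronaphthalen-2(1H)-one | C=C[C@](C)(O[Si](C)(C)C(C)(C)C)CC[C@@H]1[C@]2(C)CC[C@@H](Br)C(C)(C)[C@H]2CCC1=O | intermediate
12 | (1R,2R,4aS,6R,8aR)-6-bromo-1-{(3R)-3-[(tert-butyldimethylsilyl)oxy]-3-methylpent-4-en-1-yl}-2,5,5,8a-tetramethyldecahydronaphthalen-2-ol | C=C[C@](C)(O[Si](C)(C)C(C)(C)C)CC[C@@H]1[C@]2(C)CC[C@@H](Br)C(C)(C)[C@H]2CC[C@@]1(C)O | intermediate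
13 | (1R,2R,4aS,6R,8aR)-6-bromo-1-[(3R)-3-hydroxy-3-methylpent-4-en-1-yl]-2,5,5,8a-tetramethyldecahydronaphthalen-2-ol | C=C[C@](C)(O)CC[C@@H]1[C@]2(C)CC[C@@H](Br)C(C)(C)[C@H]2CC[C@@]1(C)O | target

**Totals**
Total steps: 9. Longest linear sequence: 9 steps (1 → 13); 7 enters as a purchased fragment in step 5.

**Steps most likely to fail**

Step 6 (level of asymmetric induction; exocyclic versus endocyclic proton loss; any minor ring diastereomer is removed by chromatography at 9 or 12, since C-13 is fixed). The fallback sets out from 8 and comes back at 9. Cyclization with Hg(OSO2CF3)2·PhNMe2 in MeNO2 at −20 °C, quenched with aqueous NaCl, captures water at C-8 and gives the chloromercurio tertiary alcohol F1 (HgCl equatorial at C-3, hydroxyl on the side-chain face). Bromodemercuration (Br2, LiBr, pyridine, O2) gives the 3-bromo-8-ol F2, the C-8 epimer of 12. At this stage the two ring diastereomers are separated. SOCl2/pyridine at 0 °C then dehydrates the equatorial tertiary alcohol, which has no antiperiplanar ring hydrogen, to the exocyclic alkene 9.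

Step 5 (Z-selectivity with a methyl alkyl ketone). The fallback sets out from aldehyde 3 (isolated after Me2S instead of NaBH4 work-up in step 2) and comes back at 8. Still–Gennari olefination with methyl 2-[bis(2,2,2-trifluoroethoxy)phosphoryl]propanoate (KN(SiMe3)2, 18-crown-6, THF, −78 °C) gives methyl (2Z,6R)-6-[(tert-butyldimethylsilyl)oxy]-2,6-dimethylocta-2,7-dienoate F3. Reduction with i-Bu2AlH gives (2Z,6R)-6-[(tert-butyldimethylsilyl)oxy]-2,6-dimethylocta-2,7-dien-1-ol F4. CBr4/PPh3 gives {[(3R,6Z)-8-bromo-3,7-dimethylocta-1,6-dien-3-yl]oxy}(tert-butyl)dimethylsilane F5. Alkylation of lithiated geranyl phenyl sulfone (n-BuLi, THF, −78 °C) gives tert-butyldimethyl{[(3R,6Z,10E)-3,7,11,15-tetramethyl-9-(phenylsulfonyl)hexadeca-1,6,10,14-tetraen-3-yl]oxy}silane F6. Reductive desulfonylation (LiBHEt3, PdCl2[Ph2P(CH2)3PPh2] cat., THF, 0 °C) gives 8.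

Step 8 (both faces of the ketone are hindered: the axial C-10 methyl on one, the axial C-9 chain on the other). The fallback sets out from 11 and comes back at 12. Dimethylsulfoxonium methylide (Me3S(O)I, NaH, DMSO, rt) adds reversibly and closes to the thermodynamic spiro-epoxide F7 (new C–C bond equatorial, oxygen axial on the face of the angular methyl). LiBHEt3 (THF, 0 °C) opens it at the CH2 terminus to give 12.

**Further compounds**
F1 | step 6 | chloromercurio analogue of F2: decalin of 12 with HgCl in place of Br (equatorial) and the C-2 carbinol epimeric (hydroxyl on the side-chain face) | C=C[C@](C)(O[Si](C)(C)C(C)(C)C)CC[C@@H]1[C@]2(C)CC[C@@H]([Hg]Cl)C(C)(C)[C@H]2CC[C@]1(C)O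
F2 | step 6 | (1R,2S,4aS,6R,8aR)-6-bromo-1-{(3R)-3-[(tert-butyldimethylsilyl)oxy]-3-methylpent-4-en-1-yl}-2,5,5,8a-tetramethyldecahydronaphthalen-2-ol | C=C[C@](C)(O[Si](C)(C)C(C)(C)C)CC[C@@H]1[C@]2(C)CC[C@@H](Br)C(C)(C)[C@H]2CC[C@]1(C)O
F3 | step 5 | methyl (2Z,6R)-6-[(tert-butyldimethylsilyl)oxy]-2,6-dimethylocta-2,7-dienoate | C=C[C@](C)(O[Si](C)(C)C(C)(C)C)CC/C=C(/C)C(=O)OC
F4 | step 5 | (2Z,6R)-6-[(tert-butyldimethylsilyl)oxy]-2,6-dimethylocta-2,7-dien-1-ol | C=C[C@](C)(O[Si](C)(C)C(C)(C)C)CC/C=C(/C)CO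
F5 | step 5 | {[(3R,6Z)-8-bromo-3,7-dimethylocta-1,6-dien-3-yl]oxy}(tert-butyl)dimethylsilane | C=C[C@](C)(O[Si](C)(C)C(C)(C)C)CC/C=C(/C)CBr
F6 | step 5 | tert-butyldimethyl{[(3R,6Z,10E)-3,7,11,15-tetramethyl-9-(phenylsulfonyl)hexadeca-1,6,10,14-tetraen-3-yl]oxy}silane (both epimers at the sulfone carbon) | C=C[C@](C)(O[Si](C)(C)C(C)(C)C)CC/C=C(/C)CC(S(=O)(=O)c1ccccc1)/C=C(\C)CCC=C(C)C
F7 | step 8 | spiro-epoxide from 11, the C-2 epimer of 10 (oxygen on the face of the angular methyl, CH2 on the side-chain face) | C=C[C@](C)(O[Si](C)(C)C(C)(C)C)CC[C@@H]1[C@]2(C)CC[C@@H](Br)C(C)(C)[C@H]2CC[C@@]13OC3
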